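**Retrosynthetic overview**

- The target is the 6-acyl chalcone of 5-hydroxy-7-methoxy-2,2-dimethyl-2H-chromene. The plan rests on the aryl–vinyl bond between Cβ of the enone and C1 of ring B (the 4-methoxyphenyl ring), with the Cα=Cβ–C(=O) unit carried as an acryloyl group on C6 of ring A.
- The last disconnection is the methoxymethyl (MOM) ether on the chelated C5 phenol; the key disconnection is the Cβ–ring B bond, made by Heck arylation of the C6 vinyl ketone with 4-iodoanisole.
- The vinyl ketone goes back to the C6 aldehyde (vinyl Grignard addition, then oxidation) once the C5 phenol is capped.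
- Rings A and B are bought as arenes. The pyran ring is the only ring formed, and it is closed early by condensation of 2,4-dihydroxy-6-methoxybenzaldehyde with 3-methylbut-2-enal followed by oxa-6π electrocyclisation; the aldehyde comes from formylation of 5-methoxyresorcinol.

Key step: step 6

Remark on the chemistry: the target has no stereocentre and its only stereo element is the E enone, set in step 6. Alcohol 11 is carried as the racemate because step 5 removes its stereocentre.

**Route**

Step 1
Reactants: 1 5-methoxyresorcinol
Product: 3 2,4-dihydroxy-6-methoxybenzaldehyde, via aryl iminium chloride 2 (not isolated)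
Conditions: POCl3, DMF, MeCN, 0 °C → rt; then H2O, 50 °C
Reagents that add atoms: N,N-dimethylformamide, CN(C)C=O (formyl carbon); water, O (carbonyl oxygen)
Why: Vilsmeier–Haack formylation, in which the chloroiminium electrophile should attack one of the two equivalent ring carbons ortho to one hydroxyl and para to the other, and hydrolysis of iminium salt 2 releases the aldehyde; the minor 2,6-dihydroxy-4-methoxy isomer should be separable by chromatography.

Step 2
Reactants: 3 2,4-dihydroxy-6-methoxybenzaldehyde; 4 3-methylbut-2-enal
Product: 6 5-hydroxy-7-methoxy-2,2-dimethyl-2H-chromene-6-carbaldehyde, via ortho-quinone methide 5 (not isolated)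
Conditions: ethylenediammonium diacetate (cat.), xylene, reflux
Reagents that add atoms: none
Why: Knoevenagel-type condensation of ring carbon C3 with the enal should give quinone methide 5, which closes by oxa-6π electrocyclisation onto the unchelated C4 oxygen; C3 is the expected site because the hydrogen bond between the C2 hydroxyl and the formyl group fixes C3=C4 as the enol-like bond of the free phenol, as in the known chromenylation of 2,4-dihydroxybenzaldehydes.

Step 3
Reactants: 6 5-hydroxy-7-methoxy-2,2-dimethyl-2H-chromene-6-carbaldehyde
Product: 8 7-methoxy-5-(methoxymethoxy)-2,2-dimethyl-2H-chromene-6-carbaldehyde, via sodium phenoxide 7 (not isolated)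
Conditions: NaH, DMF, 0 °C; then MOMCl, 0 °C → rt
Reagents that add atoms: chloromethyl methyl ether (MOMCl), COCCl
Why: Williamson-type O-alkylation (SN2 on the α-chloro ether) of sodium phenoxide 7; full deprotonation with NaH breaks the hydrogen bond to the formyl group that makes this hindered phenol sluggish with amine bases.

Step 4
Reactants: 8 7-methoxy-5-(methoxymethoxy)-2,2-dimethyl-2H-chromene-6-carbaldehyde; 9 vinylmagnesium bromide
Product: 11 rac-1-[7-methoxy-5-(methoxymethoxy)-2,2-dimethyl-2H-chromen-6-yl]prop-2-en-1-ol, via bromomagnesium alkoxide 10 (not isolated)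
Conditions: THF, −78 → 0 °C; then sat. aq NH4Cl
Reagents that add atoms: none
Why: Grignard 1,2-addition to a non-enolisable aryl aldehyde, assisted by chelation of magnesium between the flanking ether oxygens; the carbinol stereocentre forms as a racemate, which is acceptable because step 5 removes it.

Step 5
Reactants: 11 rac-1-[7-methoxy-5-(methoxymethoxy)-2,2-dimethyl-2H-chromen-6-yl]prop-2-en-1-ol
Product: 12 1-[7-methoxy-5-(methoxymethoxy)-2,2-dimethyl-2H-chromen-6-yl]prop-2-en-1-one
Conditions: activated MnO2 (excess), CH2Cl2, rt
Reagents that add atoms: none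
Why: MnO2 oxidation of a secondary alcohol that is both benzylic and allylic, under neutral heterogeneous conditions that should leave the chromene alkene and the MOM acetal untouched; the vinyl ketone should be used at once in step 6 to limit polymerisation.

Step 6
Reactants: 12 1-[7-methoxy-5-(methoxymethoxy)-2,2-dimethyl-2H-chromen-6-yl]prop-2-en-1-one; 13 4-iodoanisole
Product: 14 (E)-1-[7-methoxy-5-(methoxymethoxy)-2,2-dimethyl-2H-chromen-6-yl]-3-(4-methoxyphenyl)prop-2-en-1-one
Conditions: Pd(OAc)2 (5 mol %), Bu4NCl, NaHCO3, DMF, 60 °C
Reagents that add atoms: none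
Why: Mizoroki–Heck arylation: Pd(OAc)2 is reduced in the flask to zerovalent palladium, which adds oxidatively into the C–I bond of 13 to give an arylpalladium iodide of divalent palladium; syn carbopalladation of the terminal alkene of 12 places the aryl group on Cβ and palladium on Cα, and syn β-hydride elimination with loss of HI to the base returns the catalyst. The closest known reaction type is the Heck coupling of aryl vinyl ketones with aryl iodides to give chalcones. No ring is closed and no stereocentre is formed. The E geometry follows from the syn insertion and syn elimination sequence, which passes through the rotamer with the aryl and acyl groups anti and gives the more stable trans enone. The step needs site selectivity between the acryloyl alkene and the chromene C3=C4 bond; the monosubstituted electron-poor alkene should insert far faster than the cis-disubstituted alkene next to the quaternary C2, and the polarisation of the enone directs the aryl group to Cβ. The C5 phenol is capped as its MOM ether so that it cannot add to the vinyl ketone and close a chroman-4-one, and the ligand-free conditions with a mild inorganic base avoid amine-triggered oligomerisation of 12.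

Step 7
Reactants: 14 methoxymethyl ether of the target
Product: 15 target
Conditions: 3 M aq HCl, MeOH, rt → 40 °C
Reagents that add atoms: none
Why: Acid-catalysed acetal solvolysis of the MOM ether in methanol; the MOM group ortho to the ketone is especially labile and the freed phenol is held in a hydrogen bond to the carbonyl, so mild acid should suffice without flavanone closure or addition to the chromene alkene.

**Compound list**

1 | 5-methoxyresorcinol (5-methoxybenzene-1,3-diol) | COc1cc(O)cc(O)c1 | starting material
2 | [(2,4-dihydroxy-6-methoxyphenyl)methylidene]dimethylammonium chloride (aryl iminium chloride) | C[N+](C)=Cc1c(O)cc(O)cc1OC.[Cl-] | intermediate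
3 | 2,4-dihydroxy-6-methoxybenzaldehyde | COc1cc(O)cc(O)c1C=O | intermediate
4 | 3-methylbut-2-enal | CC(C)=CC=O | starting material
5 | (3Z)-2-hydroxy-6-methoxy-3-(3-methylbut-2-en-1-ylidene)-4-oxocyclohexa-1,5-diene-1-carbaldehyde (ortho-quinone methide, dienyl chain on the side of the C4 carbonyl) | O=CC1=C(O)/C(=C/C=C(C)C)C(=O)C=C1OC | intermediate
6 | 5-hydroxy-7-methoxy-2,2-dimethyl-2H-chromene-6-carbaldehyde | COc1cc2c(c(O)c1C=O)C=CC(C)(C)O2 | intermediate
7 | sodium 6-formyl-7-methoxy-2,2-dimethyl-2H-chromen-5-olate | COc1cc2c(c([O-])c1C=O)C=CC(C)(C)O2.[Na+] | intermediate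
8 | 7-methoxy-5-(methoxymethoxy)-2,2-dimethyl-2H-chromene-6-carbaldehyde | COCOc1c(C=O)c(OC)cc2c1C=CC(C)(C)O2 | intermediate
9 | vinylmagnesium bromide | C=C[Mg]Br | starting material
10 | bromomagnesium 1-[7-methoxy-5-(methoxymethoxy)-2,2-dimethyl-2H-chromen-6-yl]prop-2-en-1-olate (racemate) | C=CC(O[Mg]Br)c1c(OC)cc2c(c1OCOC)C=CC(C)(C)O2 | intermediate
11 | rac-1-[7-methoxy-5-(methoxymethoxy)-2,2-dimethyl-2H-chromen-6-yl]prop-2-en-1-ol (racemate) | C=CC(O)c1c(OC)cc2c(c1OCOC)C=CC(C)(C)O2 | intermediate
12 | 1-[7-methoxy-5-(methoxymethoxy)-2,2-dimethyl-2H-chromen-6-yl]prop-2-en-1-one | C=CC(=O)c1c(OC)cc2c(c1OCOC)C=CC(C)(C)O2 | intermediate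
13 | 4-iodoanisole | COc1ccc(I)cc1 | starting material
14 | (E)-1-[7-methoxy-5-(methoxymethoxy)-2,2-dimethyl-2H-chromen-6-yl]-3-(4-methoxyphenyl)prop-2-en-1-one | COc1ccc(/C=C/C(=O)c2c(OC)cc3c(c2OCOC)C=CC(C)(C)O3)cc1 | intermediate
15 | (E)-1-(5-hydroxy-7-methoxy-2,2-dimethyl-2H-chromen-6-yl)-3-(4-methoxyphenyl)prop-2-en-1-one | COc1ccc(/C=C/C(=O)c2c(OC)cc3c(c2O)C=CC(C)(C)O3)cc1 | target

**Step count and risk**

Total steps: 7. Longest linear sequence: 7 steps, from 5-methoxyresorcinol 1 to the target 15.

Steps most likely to fail:

Step 6 (Heck arylation). Oligomerisation of the vinyl ketone under warm basic conditions may outpace carbopalladation, a second arylation at Cβ of the product may occur, or the catalyst may deposit as palladium black before conversion is complete. The fallback builds the enone by carbonyl condensation and sets out from aldehyde 8. Addition of MeMgBr (THF, 0 °C) should give the methyl carbinol rac-1-[7-methoxy-5-(methoxymethoxy)-2,2-dimethyl-2H-chromen-6-yl]ethanol F1. Oxidation with Dess–Martin periodinane (CH2Cl2, NaHCO3, rt) should give the methyl ketone 1-[7-methoxy-5-(methoxymethoxy)-2,2-dimethyl-2H-chromen-6-yl]ethanone F2. Claisen–Schmidt condensation of this ketone with 4-methoxybenzaldehyde (KOH, EtOH/H2O, rt) forms the Cα=Cβ bond with E geometry and comes back to the route at 14, before step 7.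

Step 2 (chromene annulation). The C–C bond may form at C5 instead of C3, the pyran may close onto the chelated oxygen, or the enal may self-condense under the amine salt. The fallback separates O–C from C–C bond formation and sets out from 3. Selective O-alkylation of the unchelated C4 hydroxyl with 3-chloro-3-methylbut-1-yne (K2CO3, KI, acetone, reflux) should give the aryl propargyl ether 2-hydroxy-6-methoxy-4-[(2-methylbut-3-yn-2-yl)oxy]benzaldehyde F3. Heating this ether (N,N-diethylaniline, 190 °C) should trigger an aromatic Claisen rearrangement to C3, a [1,5]-hydrogen shift and oxa-6π closure, coming back to the route at 6.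

Step 7 (MOM removal). Acid may promote conjugate addition of the freed phenol to the enone (flavanone closure) or addition of HCl or methanol across the chromene alkene. The fallback avoids both the protecting group and the late acid step and sets out from 6. Excess MeMgBr (THF, 0 °C → rt) should give the diol rac-6-(1-hydroxyethyl)-7-methoxy-2,2-dimethyl-2H-chromen-5-ol F4. Selective benzylic oxidation with MnO2 (CH2Cl2, rt) should give the chelated hydroxy ketone 1-(5-hydroxy-7-methoxy-2,2-dimethyl-2H-chromen-6-yl)ethanone F5. Claisen–Schmidt condensation of this ketone with 4-methoxybenzaldehyde (KOH, EtOH, rt) comes back to the route at the target 15.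

**Further compounds**

F1 | step 6 | rac-1-[7-methoxy-5-(methoxymethoxy)-2,2-dimethyl-2H-chromen-6-yl]ethanol | CC(O)c1c(OC)cc2c(c1OCOC)C=CC(C)(C)O2
F2 | step 6 | 1-[7-methoxy-5-(methoxymethoxy)-2,2-dimethyl-2H-chromen-6-yl]ethanone | CC(=O)c1c(OC)cc2c(c1OCOC)C=CC(C)(C)O2
F3 | step 2 | 2-hydroxy-6-methoxy-4-[(2-methylbut-3-yn-2-yl)oxy]benzaldehyde | COc1cc(OC(C)(C)C#C)cc(O)c1C=O
F4 | step 7 | rac-6-(1-hydroxyethyl)-7-methoxy-2,2-dimethyl-2H-chromen-5-ol | CC(O)c1c(OC)cc2c(c1O)C=CC(C)(C)O2
F5 | step 7 | 1-(5-hydroxy-7-methoxy-2,2-dimethyl-2H-chromen-6-yl)ethanone | CC(=O)c1c(OC)cc2c(c1O)C=CC(C)(C)O2
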